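Readings and results were generated by integration for substances that don't exist; the scatter is artificial.

Start from Sunday's run, where the left-handed substrate has already fallen by the first reading at 0.250 h.

| flask | left-handed substrate | right-handed substrate | coupling partner | free catalyst | impurity | remark |
|---|---|---|---|---|---|---|
| Sunday's | 0.10 M | 0.10 M | 1.5 equiv | 1 mol% | 0.66 mM | run made earlier |
| Wednesday's | 0.10 M | 0.10 M | 2.2 equiv | 1 mol% | 0.66 mM | run made earlier |
| flask | 0.10 M | 0.10 M | 3.00 equiv | 1 mol% | 0.66 mM |  |

| run | time / h | left-handed product / % | left-handed substrate / % |
|---|---|---|---|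
| Sunday's | 0.250 | 6.9 | 42.8 |
| Sunday's | 0.667 | 14.9 | 34.3 |
| Sunday's | 1.33 | 24.2 | 25.6 |
| Sunday's | 3.00 | 35.8 | 14.1 |
| Wednesday's | 0.833 | 25.2 | 25.6 |
| Wednesday's | 1.50 | 34.6 | 16.0 |
| Wednesday's | 2.50 | 42.1 | 7.5 |
| Wednesday's | 3.00 | 44.1 | 5.6 |

(standard deviation of a reading: 0.3 percentage points)

- apparent order in free catalyst when 30% of the left-handed substrate and right-handed substrate together are converted (percent change of the rate of making left-handed product for one percent more free catalyst charged)
- apparent order in coupling partner when 30% of the left-handed substrate and right-handed substrate together are converted (percent change of the rate of making left-handed product for one percent more coupling partner charged)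
- factor on the rate of making left-handed product when 30% of the left-handed substrate and right-handed substrate together are converted if coupling partner is charged twice over

Climb the ladder of times from the fastest rung. Take the pseudo-first-order constant of the left-handed substrate over each interval. Sunday's run opens at 0.622 h⁻¹ and then reads 0.531 h⁻¹, so it shows no lag and starts higher than it continues. Assume as the fastest rung that in Sunday's run the impurity has acted on the catalyst before 0.250 h, which is shorter than the left-handed substrate's lifetime of 1.61 h. On the middle rung, Wednesday's run reads 0.705 h⁻¹, a lifetime of 1.42 h. On the slowest rung, Sunday's constant sinks to 0.357 h⁻¹ by 3.00 h, which suits a partner wearing down over hours.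

So treat the working catalyst in the new flask as a fixed amount after the fastest rung. Let C₀ be the charge, 1.00 mM on the left-handed substrate, and Y₀ the impurity, 0.66 mM. Assume each impurity takes one catalyst, which no run tests. The working amount is W = C₀ − Y₀ = 0.340 mM. With Y₀ held fixed, extra catalyst falls wholly on W; take the rate at fixed conversion to be proportional to W. One percent more C₀ therefore gives Λ percent more W, where Λ, the poison leverage, is the charge over what stays working: 2.94.

The forecast gives 1.5, 1.1 and 2.1, differs from my 2.94 on the catalyst, and says of that figure: “This is a guess”.

The flask gives 3.0 in catalyst, 1.2 in partner and a factor of 2.23 on doubling the partner.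

    free catalyst + left-handed substrate ⇌ catalyst intermediate A (K = 19.0 M⁻¹, k = 160 M⁻¹ s⁻¹)
    free catalyst + right-handed substrate ⇌ catalyst intermediate B (K = 21.0 M⁻¹, k = 95.0 M⁻¹ s⁻¹)
    coupling partner + catalyst intermediate A → free catalyst + left-handed product (k = 0.800 M⁻¹ s⁻¹)
    coupling partner + catalyst intermediate B → free catalyst + right-handed product (k = 0.170 M⁻¹ s⁻¹)
    coupling partner → decomposition product (k = 2.30 × 10⁻⁶ s⁻¹)
    free catalyst + impurity → spent catalyst (k = 140 M⁻¹ s⁻¹)

In this flask, spent catalyst reads 66.0% of the catalyst charged at 0.400 h, with impurity at 0%. Use Λ once more: its inverse puts 34.0% of the charge in the working round. At 2.00 h the flask holds free catalyst 14.5%, catalyst intermediate A 2.45% and catalyst intermediate B 17.1%, together 34.1%.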